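The readings stem from a simulated flask for an exercise, noise included.

| flask | E | X | remark | time |
|---|---|---|---|---|
| dusk | 0.20 mM | 0.020 mM | run made earlier |  |
| winter | 0.10 mM | 0.020 mM | run made earlier |  |
| spring | 0.15 mM | 0.020 mM | run made earlier |  |
| noon | 0.20 mM | 0.010 mM | run made earlier |  |
| alder | 0.20 mM | 0.0200 mM | one stirred flow tank at steady state, fed with the mixture as stated, mean residence time 2.0 min |  |
| maple | 0.20 mM (fed, over 1.60 min) | 0.0200 mM | a stirred flask in which E is dosed at a steady rate over 1.60 min without added volume, worked up at 2.0 min | 2.0 min |
| larch | 0.20 mM | 0.0200 mM | a closed flask charged with all of it at once and left for 2.0 min | 2.0 min |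

- dusk (time / s: Q / %, E / %): 20.0: 33.6, 55.8; 40.0: 53.8, 34.2; 50.0: 57.4, 27.6; 80.0: 71.5, 14.1
- winter (time / s: Q / %, E / %): 12.0: 22.3, 68.1; 30.0: 43.6, 42.4; 60.0: 61.9, 19.4; 90.0: 71.1, 7.7
- spring (time / s: Q / %, E / %): 12.0: 21.4, 68.5; 30.0: 43.5, 41.0; 60.0: 64.1, 21.5; 90.0: 74.4, 9.5
- noon (time / s: Q / %, E / %): 10.0: 19.7, 76.5; 20.0: 33.0, 58.2; 40.0: 54.5, 34.4; 90.0: 76.8, 12.1

(standard deviation of a reading: 1 percentage point)

- the stated concentrations are those of everything mixed, before any reaction; amounts are the same in each set-up
- the analysis behind the earlier runs scatters by 1 percentage point, standard deviation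
- the feed brings no volume worth counting
- the earlier runs were made in a closed, stirred flask

- the set-up with the highest amount of Q at the outlet or at the end, in percent of the E put in ("none" if the first two lie within 2 percentage points) (alder / maple / larch / none)
- amount of Q at the outlet or at the end, in percent of the E put in, alder
- amount of Q at the outlet or at the end, in percent of the E put in, maple
- amount of Q at the outlet or at the end, in percent of the E put in, larch

- At early times dusk, charged as larch, loses E at 1.75 /min per E present, while Q appears at 1.33 /min: Q gained over 20.0 s divided by that stretch's logarithmic mean [E] and by the time. This first-order constant of Q is kQ.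
- Noon, with X at half of dusk, reads 1.35 /min, and winter, with E at half, reads 1.34 /min; both match dusk, so the rate of Q follows [E] to the first power.
- The first slowing is in E's loss: Q's early share, the selectivity, is 76.0%, but from 40.0 s to 80.0 s dusk loses E at 1.33 /min, slower by a factor 1.32 and level with kQ.
- The second slowing is [E] itself: at 80.0 s E reads 14.1%, so Q's rate is down by a factor 7.09. Carried on to 2.0 min at that late constant, the reckoning here puts E at 5.81% and gives larch 79.8% of Q.
- A tank works at its outlet [E] throughout, so alder's Q is kQ times residence time times outlet E. With dusk's mean constant to 40.0 s, 1.61 /min, outlet E is 23.7% and Q is 63.1%.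
- The forecast names larch, with 65% for alder, 67% for maple and 80.5% for larch: “Conversion decides; the trap is nearly exhausted everywhere.” Its alder stands above the reckoning here.
- The flasks give 65.1% for alder, 66.3% for maple and 79.1% for larch, so larch leads.

    E → Q (k = 0.0220 /s)
    2 E → G (k = 6.20 /M/s)
    E + G → J (k = 160 /M/s)
    2 E → D (k = 0.110 /M/s)
    E + X → L (k = 650 /M/s)

- By its first-order step alone E has a half-life of 0.53 min, shorter than the 0.89 min of E by its second-order step with the added species in larch, that species held at its charge. Dividing each simulated Q by kQ and 2.0 min gives an implied time-mean E of 29.7% in larch, above the implied outlet E of 24.5% in alder.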